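The benzene ring is made last. The arene of the chromanol carries O1 on C8a, a methyl on C8 and the hydroxyl on C6, which is the imprint of three alkynes: C8a≡C8, C4a≡C5 and C6≡C7. Two of them are tied together through O1–C2–C3–C4, so a ruthenium-catalysed [2+2+2] cycloaddition of a tertiary ynol-ether 1,7-diyne with ethynyl-Bpin closes the dihydropyran and the benzene ring in one operation and leaves boron at C6 as the masked phenol. The precursor is a farnesol-derived (R)-tertiary propynyl ether bearing a but-3-ynyl arm; its stereocentre, set by Sharpless epoxidation, is untouched. The terminal E-methyl is oxidised to the acid afterwards.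

Key step: step 7

Remarks on the chemistry (assumptions):
- Atoms carry chroman numbers (O1, C2, C3, C4, C4a, C5–C8, C8a) in the target and in the open-chain diyne.
- The target is 2R. With the priority order O > ring-side CH2 > side-chain CH2 > CH3, the same spatial arrangement is R at C3 of the epoxide, in the tertiary alcohol and in the diyne, so the (2R,3R)-epoxide of farnesol (from D-(−)-diethyl tartrate) is the one required.
- The alkyne is protected with iPr3Si rather than Me3Si because it has to pass a potassium alkoxide and n-BuLi.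
- The alkyne arm is attached while the tertiary oxygen is still part of the oxirane, so the free tertiary alcohol never coexists with a primary sulfonate.

Step 1
Reactants: 1 (2E,6E)-farnesol
Product: 2 (2R,3R)-2,3-epoxyfarnesol
Conditions: Ti(OiPr)4 (5 mol %), D-(−)-diethyl tartrate (7 mol %), t-BuOOH, 4 Å MS, CH2Cl2, −20 °C
Reagents that add atoms: tert-butyl hydroperoxide, CC(C)(C)OO
Why: Sharpless asymmetric epoxidation: the titanium tartrate complex epoxidises only the allylic 2,3-alkene, and D-(−)-diethyl tartrate directs oxygen to the face that gives the (2R,3R)-epoxide, whose C3 becomes C2 of the chroman.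

Step 2
Reactants: 2 (2R,3R)-2,3-epoxyfarnesol; 3 ethynyltriisopropylsilane
Product: 6 triisopropyl{3-[(2R,3R)-3-[(3E)-4,8-dimethylnona-3,7-dien-1-yl]-3-methyloxiran-2-yl]prop-1-yn-1-yl}silane, via epoxy triflate 4 (not isolated), via lithium (triisopropylsilyl)acetylide 5 (not isolated)
Conditions: Tf2O, Et3N, CH2Cl2, −78 °C; then 5 (2.5 equiv, from 3 and n-BuLi, THF, −78 °C), DMPU, −78 → −20 °C
Reagents that add atoms: none
Why: Primary triflates of 2,3-epoxy alcohols are displaced by lithium acetylides (SN2) at low temperature before the oxirane is attacked, and because the tertiary oxygen is still locked in the oxirane no γ-hydroxy sulfonate that could close to an oxetane is ever formed; both stereocentres are untouched.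

Step 3
Reactants: 6 epoxy alkyne
Product: 7 (5R,8E)-5,9,13-trimethyl-1-(triisopropylsilyl)tetradeca-8,12-dien-1-yn-5-ol
Conditions: LiEt3BH, THF, 0 °C → rt; then H2O
Reagents that add atoms: none
Why: Lithium triethylborohydride opens trisubstituted epoxides by SN2 attack at the less substituted carbon, so the hydride enters at the CH carbon and the tertiary C–O bond, with its R configuration, is kept.

Step 4
Reactants: 7 tertiary alcohol; 8 trichloroethylene
Product: 11 (5R,8E)-5-{[(E)-1,2-dichloroethenyl]oxy}-5,9,13-trimethyl-1-(triisopropylsilyl)tetradeca-8,12-dien-1-yne, via potassium alkoxide 9 (not isolated), via dichloroacetylene 10 (not isolated)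
Conditions: KH, THF, 0 °C; then 8, 0 °C → rt
Reagents that add atoms: none
Why: First stage of the trichloroethylene route to ynol ethers: the alkoxide eliminates HCl from 8 to give dichloroacetylene and adds to it in anti fashion, and the bulky iPr3Si group keeps the alkoxide away from silicon.

Step 5
Reactants: 11 dichlorovinyl ether
Product: 14 (5R,8E)-5,9,13-trimethyl-5-(prop-1-yn-1-yloxy)-1-(triisopropylsilyl)tetradeca-8,12-dien-1-yne, via chloroalkynyl ether 12 (not isolated), via lithium alkoxyacetylide 13 (not isolated)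
Conditions: n-BuLi (2.3 equiv), THF, −78 → −40 °C; then MeI, DMPU, −78 → 0 °C
Reagents that add atoms: iodomethane, CI
Why: Second stage of the same ynol ether synthesis: dehydrochlorination and chlorine–lithium exchange give the lithium alkoxyacetylide, which MeI methylates at carbon (the future C8 methyl) without involving the carbinol centre.

Step 6
Reactants: 14 silyl-protected diyne
Product: 15 (5R,8E)-5,9,13-trimethyl-5-(prop-1-yn-1-yloxy)tetradeca-8,12-dien-1-yne
Conditions: Bu4NF, THF, 0 °C → rt; NaHCO3 work-up, Et3N-treated silica, below 30 °C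
Reagents that add atoms: none
Why: Fluoride-induced protodesilylation of the alkynylsilane runs under basic conditions that an ynol ether tolerates, provided work-up and chromatography stay non-acidic and cool.

Step 7
Reactants: 15 ynol-ether 1,7-diyne; 16 2-ethynyl-4,4,5,5-tetramethyl-1,3,2-dioxaborolane
Product: 17 2-[(2R)-2-[(3E)-4,8-dimethylnona-3,7-dien-1-yl]-2,8-dimethyl-3,4-dihydro-2H-chromen-6-yl]-4,4,5,5-tetramethyl-1,3,2-dioxaborolane
Conditions: (C5Me5)RuCl(C8H12) (10 mol %), 16 (3 equiv), ClCH2CH2Cl, 20–25 °C, 15 added slowly over several hours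
Reagents that add atoms: none
Why: Proposed new method: the (C5Me5)RuCl fragment, freed from cyclooctadiene, binds both alkynes of 15 and divalent ruthenium couples them oxidatively to a bicyclic ruthenacyclopentadiene (tetravalent ruthenium) in which C4a–C8a already exists; insertion of 16 and reductive elimination then form C5–C6 and C7–C8 and release the arene. The closest known reaction type is the (C5Me5)RuCl(C8H12)-catalysed [2+2+2] cycloaddition of tethered diynes with terminal alkynes and alkynylboronates, together with rhodium-catalysed cyclotrimerisations of alkynyl ethers; an O-alkyl ynol ether as one arm of a 1,7-diyne has not been used in this way. The dihydropyran ring closes in the intramolecular oxidative coupling, the O1–C2–C3–C4 tether (helped by the quaternary C2) bringing C8a and C4a together, and the benzene ring closes by the intermolecular insertion and reductive elimination. No stereocentre is created: none of the four bonds at C2 takes part, so the R configuration from step 1 is kept. The step needs boron at C6 (meta to the C8 methyl) and not at C7, which sterics should secure because the Bpin-bearing carbon of 16 bonds to the unsubstituted C5 terminus, away from the methyl-bearing C8. Cross- over self-trimerisation is favoured by excess 16 and slow addition of 15, and the ambient temperature keeps the tertiary ynol ether from retro-ene loss of ketene and alkene.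

Step 8
Reactants: 17 arylboronate
Product: 18 (2R)-2-[(3E)-4,8-dimethylnona-3,7-dien-1-yl]-2,8-dimethyl-3,4-dihydro-2H-chromen-6-ol
Conditions: H2O2 (30 % aq.), NaOH (aq.), THF, 0 °C, argon; then Na2S2O3, NH4Cl (aq.)
Reagents that add atoms: hydrogen peroxide, OO
Why: Hydroperoxide adds to boron and the aryl group migrates to oxygen (ipso oxidation of an arylboronate), while isolated trisubstituted alkenes do not react with alkaline H2O2.

Step 9
Reactants: 18 chromanol
Product: 19 (2R)-2-[(3E)-4,8-dimethylnona-3,7-dien-1-yl]-2,8-dimethyl-3,4-dihydro-2H-chromen-6-yl acetate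
Conditions: Ac2O, pyridine, DMAP (cat.), CH2Cl2, 0 °C → rt
Reagents that add atoms: acetic anhydride, CC(=O)OC(C)=O
Why: Acylation of the phenol (DMAP catalysis) masks the easily oxidised chromanol for the two oxidation steps that follow.

Step 10
Reactants: 19 aryl acetate
Product: 20 (2R)-2-[(3E,7E)-9-hydroxy-4,8-dimethylnona-3,7-dien-1-yl]-2,8-dimethyl-3,4-dihydro-2H-chromen-6-yl acetate
Conditions: SeO2 (0.3 equiv), t-BuOOH, salicylic acid (cat.), CH2Cl2, 0 °C → rt
Reagents that add atoms: selenium dioxide, O=[Se]=O; tert-butyl hydroperoxide, CC(C)(C)OO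
Why: Riley allylic oxidation in its catalytic SeO2/t-BuOOH form (ene reaction, then [2,3]-sigmatropic shift): the terminal isopropylidene reacts faster than the internal trisubstituted alkene and it is the (E)-methyl that is oxidised, which gives the (E)-allylic alcohol.

Step 11
Reactants: 20 allylic alcohol
Product: 22 (2E,6E)-9-[(2R)-6-acetoxy-2,8-dimethyl-3,4-dihydro-2H-chromen-2-yl]-2,6-dimethylnona-2,6-dienoic acid, via enal 21 (not isolated)
Conditions: PhI(OAc)2, TEMPO (cat.), CH2Cl2, rt; then NaClO2, NaH2PO4, 2-methyl-2-butene, t-BuOH/H2O, 0 °C → rt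
Reagents that add atoms: sodium chlorite, [Na+].[O-]Cl=O
Why: TEMPO/PhI(OAc)2 oxidises the allylic alcohol to the enal without over-oxidation or isomerisation and Pinnick oxidation then gives the acid, 2-methyl-2-butene scavenging HOCl so that the other alkene and the arene are spared.

Step 12
Reactants: 22 acetoxy acid
Product: 23 (2E,6E)-9-[(2R)-6-hydroxy-2,8-dimethyl-3,4-dihydro-2H-chromen-2-yl]-2,6-dimethylnona-2,6-dienoic acid (target)
Conditions: LiOH, THF/H2O (degassed), rt, argon; then 1 M HCl to pH 3
Reagents that add atoms: none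
Why: Saponification of the aryl acetate under exclusion of air; the acid is carried as its carboxylate and released on acidification, and the E-alkenes and C2 are not affected.

Compound list

1 | (2E,6E)-farnesol, (2E,6E)-3,7,11-trimethyldodeca-2,6,10-trien-1-ol | CC(C)=CCC/C(C)=C/CC/C(C)=C/CO | starting material
2 | (2R,3R)-2,3-epoxyfarnesol, [(2R,3R)-3-[(3E)-4,8-dimethylnona-3,7-dien-1-yl]-3-methyloxiran-2-yl]methanol | OC[C@H]1O[C@]1(C)CC/C=C(\C)CCC=C(C)C | intermediate
3 | ethynyltriisopropylsilane | C#C[Si](C(C)C)(C(C)C)C(C)C | starting material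
4 | [(2R,3R)-3-[(3E)-4,8-dimethylnona-3,7-dien-1-yl]-3-methyloxiran-2-yl]methyl trifluoromethanesulfonate | FC(F)(F)S(=O)(=O)OC[C@H]1O[C@]1(C)CC/C=C(\C)CCC=C(C)C | intermediate
5 | lithium (triisopropylsilyl)acetylide | [Li]C#C[Si](C(C)C)(C(C)C)C(C)C | intermediate
6 | triisopropyl{3-[(2R,3R)-3-[(3E)-4,8-dimethylnona-3,7-dien-1-yl]-3-methyloxiran-2-yl]prop-1-yn-1-yl}silane | CC(C)[Si](C(C)C)(C(C)C)C#CC[C@H]1O[C@]1(C)CC/C=C(\C)CCC=C(C)C | intermediate
7 | (5R,8E)-5,9,13-trimethyl-1-(triisopropylsilyl)tetradeca-8,12-dien-1-yn-5-ol | CC(C)[Si](C(C)C)(C(C)C)C#CCC[C@](C)(O)CC/C=C(\C)CCC=C(C)C | intermediate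
8 | trichloroethylene | ClC=C(Cl)Cl | starting material
9 | potassium (5R,8E)-5,9,13-trimethyl-1-(triisopropylsilyl)tetradeca-8,12-dien-1-yn-5-olate | CC(C)[Si](C(C)C)(C(C)C)C#CCC[C@](C)(O[K])CC/C=C(\C)CCC=C(C)C | intermediate
10 | dichloroacetylene | ClC#CCl | intermediate
11 | (5R,8E)-5-{[(E)-1,2-dichloroethenyl]oxy}-5,9,13-trimethyl-1-(triisopropylsilyl)tetradeca-8,12-dien-1-yne | CC(C)[Si](C(C)C)(C(C)C)C#CCC[C@](C)(O/C(Cl)=C\Cl)CC/C=C(\C)CCC=C(C)C | intermediate
12 | (5R,8E)-5-[(chloroethynyl)oxy]-5,9,13-trimethyl-1-(triisopropylsilyl)tetradeca-8,12-dien-1-yne | CC(C)[Si](C(C)C)(C(C)C)C#CCC[C@](C)(OC#CCl)CC/C=C(\C)CCC=C(C)C | intermediate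
13 | ({[(5R,8E)-5,9,13-trimethyl-1-(triisopropylsilyl)tetradeca-8,12-dien-1-yn-5-yl]oxy}ethynyl)lithium | CC(C)[Si](C(C)C)(C(C)C)C#CCC[C@](C)(OC#C[Li])CC/C=C(\C)CCC=C(C)C | intermediate
14 | (5R,8E)-5,9,13-trimethyl-5-(prop-1-yn-1-yloxy)-1-(triisopropylsilyl)tetradeca-8,12-dien-1-yne | CC(C)[Si](C(C)C)(C(C)C)C#CCC[C@](C)(OC#CC)CC/C=C(\C)CCC=C(C)C | intermediate
15 | (5R,8E)-5,9,13-trimethyl-5-(prop-1-yn-1-yloxy)tetradeca-8,12-dien-1-yne | C#CCC[C@](C)(OC#CC)CC/C=C(\C)CCC=C(C)C | intermediate
16 | 2-ethynyl-4,4,5,5-tetramethyl-1,3,2-dioxaborolane | C#CB1OC(C)(C)C(C)(C)O1 | starting material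
17 | 2-[(2R)-2-[(3E)-4,8-dimethylnona-3,7-dien-1-yl]-2,8-dimethyl-3,4-dihydro-2H-chromen-6-yl]-4,4,5,5-tetramethyl-1,3,2-dioxaborolane | C/C(=C\CC[C@]1(C)CCc2cc(B3OC(C)(C)C(C)(C)O3)cc(C)c2O1)CCC=C(C)C | intermediate
18 | (2R)-2-[(3E)-4,8-dimethylnona-3,7-dien-1-yl]-2,8-dimethyl-3,4-dihydro-2H-chromen-6-ol | C/C(=C\CC[C@]1(C)CCc2cc(O)cc(C)c2O1)CCC=C(C)C | intermediate
19 | (2R)-2-[(3E)-4,8-dimethylnona-3,7-dien-1-yl]-2,8-dimethyl-3,4-dihydro-2H-chromen-6-yl acetate | C/C(=C\CC[C@]1(C)CCc2cc(OC(C)=O)cc(C)c2O1)CCC=C(C)C | intermediate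
20 | (2R)-2-[(3E,7E)-9-hydroxy-4,8-dimethylnona-3,7-dien-1-yl]-2,8-dimethyl-3,4-dihydro-2H-chromen-6-yl acetate | C/C(=C\CC[C@]1(C)CCc2cc(OC(C)=O)cc(C)c2O1)CC/C=C(\C)CO | intermediate
21 | (2R)-2-[(3E,7E)-4,8-dimethyl-9-oxonona-3,7-dien-1-yl]-2,8-dimethyl-3,4-dihydro-2H-chromen-6-yl acetate | C/C(=C\CC[C@]1(C)CCc2cc(OC(C)=O)cc(C)c2O1)CC/C=C(\C)C=O | intermediate
22 | (2E,6E)-9-[(2R)-6-acetoxy-2,8-dimethyl-3,4-dihydro-2H-chromen-2-yl]-2,6-dimethylnona-2,6-dienoic acid | C/C(=C\CC[C@]1(C)CCc2cc(OC(C)=O)cc(C)c2O1)CC/C=C(\C)C(=O)O | intermediate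
23 | (2E,6E)-9-[(2R)-6-hydroxy-2,8-dimethyl-3,4-dihydro-2H-chromen-2-yl]-2,6-dimethylnona-2,6-dienoic acid | C/C(=C\CC[C@]1(C)CCc2cc(O)cc(C)c2O1)CC/C=C(\C)C(=O)O | target

Total step count: 12. Longest linear sequence: 12 steps (1 → 23).

Steps most likely to fail

Step 7 (Proposed new method). The cyclotrimerisation may stall or run unselectively: the boryl alkyne may insert in the reverse sense (boron at C7), the terminal alkynes may self-oligomerise, or the ynol ether may be hydrated or fragment before the ruthenacycle forms. The fallback builds the chroman by known C–C and C–O couplings and puts boron on afterwards; it sets out from 2 and returns at 17.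
- Iodination of 2 (PPh3, I2, imidazole) should give the epoxy iodide (2S,3R)-3-[(3E)-4,8-dimethylnona-3,7-dien-1-yl]-2-(iodomethyl)-3-methyloxirane F1. It has the same spatial arrangement as 2; only the descriptor at the CH carbon changes.
- Zinc dust in warm ethanol should eliminate F1 reductively to (3R,6E)-nerolidol F2.
- Hydroboration of the vinyl group of F2 with 9-BBN and B-alkyl Suzuki–Miyaura coupling with commercial 2-bromo-1-iodo-3-methylbenzene (PdCl2(dppf), K3PO4, THF/DMF/H2O; the C–I bond reacts first) should give (3R,6E)-1-(2-bromo-3-methylphenyl)-3,7,11-trimethyldodeca-6,10-dien-3-ol F3.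
- Intramolecular palladium-catalysed C–O coupling of the tertiary alcohol (Pd(OAc)2, 2-(di-tert-butylphosphino)-1,1′-binaphthyl, Cs2CO3, toluene, 80 °C) closes the dihydropyran ring with the C2–O bond retained and should give (2R)-2-[(3E)-4,8-dimethylnona-3,7-dien-1-yl]-2,8-dimethyl-3,4-dihydro-2H-chromene F4.
- Iridium-catalysed C–H borylation ([Ir(OMe)(C8H12)]2, 4,4′-di-tert-butyl-2,2′-bipyridine, B2pin2, THF, 60 °C) takes place at C6, the only arene C–H without an ortho substituent, and delivers 17.

Step 4. The hindered tertiary alkoxide may add too slowly to dichloroacetylene and instead attack the tethered alkyne in a 5-exo mode or decompose under the basic conditions. The fallback avoids the alkoxide altogether; it sets out from 7 and returns at 14.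
- Formylation of 7 (acetic formic anhydride, pyridine, DMAP) should give (5R,8E)-5,9,13-trimethyl-1-(triisopropylsilyl)tetradeca-8,12-dien-1-yn-5-yl formate F5.
- Wittig-type dibromomethylenation of the formyl group (PPh3, CBr4, CH2Cl2) should give (5R,8E)-5-[(2,2-dibromoethenyl)oxy]-5,9,13-trimethyl-1-(triisopropylsilyl)tetradeca-8,12-dien-1-yne F6.
- n-BuLi (2.2 equiv, THF, −78 °C) converts F6 by dehydrobromination and bromine–lithium exchange into the lithium alkoxyacetylide 13, which MeI/DMPU methylates to 14.

Step 10. The allylic oxidation may stop short of full conversion, run on to the enal, and attack the internal allylic positions as well. The fallback replaces C–H oxidation by olefin cross-metathesis; it sets out from 19 and returns at 21.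
- 19 and excess methacrolein with the second-generation Hoveyda–Grubbs catalyst (CH2Cl2, 40 °C) should exchange the terminal isopropylidene for the (E)-2-methyl-enal and give 21 directly; the more hindered internal trisubstituted alkene is left alone.
- 21 then enters the second stage of step 11. This fallback makes no compound outside the list (F0).

Further compounds

F1 | step 7 | (2S,3R)-3-[(3E)-4,8-dimethylnona-3,7-dien-1-yl]-2-(iodomethyl)-3-methyloxirane | IC[C@H]1O[C@]1(C)CC/C=C(\C)CCC=C(C)C
F2 | step 7 | (3R,6E)-nerolidol, (3R,6E)-3,7,11-trimethyldodeca-1,6,10-trien-3-ol | C=C[C@](C)(O)CC/C=C(\C)CCC=C(C)C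
F3 | step 7 | (3R,6E)-1-(2-bromo-3-methylphenyl)-3,7,11-trimethyldodeca-6,10-dien-3-ol | Cc1cccc(CC[C@](C)(O)CC/C=C(\C)CCC=C(C)C)c1Br
F4 | step 7 | (2R)-2-[(3E)-4,8-dimethylnona-3,7-dien-1-yl]-2,8-dimethyl-3,4-dihydro-2H-chromene | C/C(=C\CC[C@]1(C)CCc2cccc(C)c2O1)CCC=C(C)C
F5 | step 4 | (5R,8E)-5,9,13-trimethyl-1-(triisopropylsilyl)tetradeca-8,12-dien-1-yn-5-yl formate | CC(C)[Si](C(C)C)(C(C)C)C#CCC[C@](C)(OC=O)CC/C=C(\C)CCC=C(C)C
F6 | step 4 | (5R,8E)-5-[(2,2-dibromoethenyl)oxy]-5,9,13-trimethyl-1-(triisopropylsilyl)tetradeca-8,12-dien-1-yne | CC(C)[Si](C(C)C)(C(C)C)C#CCC[C@](C)(OC=C(Br)Br)CC/C=C(\C)CCC=C(C)C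
F0 | step 10 | none | none
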